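Start from the small charge of free catalyst, 1.7 mM against 1.7 M of substrate and 1.70 M of reagent, in a closed, stirred, isothermal flask. The larch run is this very flask followed so far, read with a scatter of 0.5 percentage points, and its readings are of target and substrate.

larch run (percent of the substrate charged)

| time / h | target / % | substrate / % |
|---|---|---|
| 0.667 | 1.8 | 98.2 |
| 1.33 | 3.3 | 96.8 |
| 2.00 | 4.8 | 95.6 |
| 3.00 | 6.7 | 94.2 |
| 4.00 | 8.9 | 90.9 |

(each reading ± 0.5 percentage points)

- apparent order in reagent when 30% of the substrate are converted (percent change of the rate of making target for one percent more reagent charged)
- factor on the rate of making target when 30% of the substrate are converted if free catalyst is charged twice over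

Take the slope through the last reading, 0.0378 M h⁻¹ of target, which is one turn of the catalyst in 162 s. Then define the reagent clock, the time in which the charged reagent would be gone if each target took one reagent and nothing else took any: 44.9 h.

By that clock, reach the asked conversion at 13.5 h with 1.19 M of reagent standing, so that one percent more charge means 1.43 percent more reagent there. A rate first order in reagent would then show an order of 1.43, and a saturated one would show none.

Object at once: the readings look straight, but by the clock reagent had fallen by just 8.90% at the last reading, too little to bend a line at this scatter, and no earlier run changes reagent or catalyst. Treat the order as a guess, then, and since meeting reagent is presumably one of several steps in a turn, commit to 0.5.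

For the catalyst, first order gives a factor of 2. Object again: the clock is a supposition, and if reagent leaks away by another road, a faster flask reaches the conversion with more reagent in hand, which pushes the factor a little above that.

The forecast gives 0.8 against my 0.5 and 1.9 against my 2, and of the first it says “I guess partial saturation”.

The flask gives an order of 0.22 and a factor of 2.24.

    substrate + free catalyst ⇌ catalyst intermediate A (K = 1.40 M⁻¹, k = 0.00780 M⁻¹ s⁻¹)
    catalyst intermediate C → free catalyst + target (k = 0.0330 s⁻¹)
    catalyst intermediate B → released group + catalyst intermediate C (k = 0.0210 s⁻¹)
    2 reagent → self-condensation product (k = 1.20 × 10⁻⁵ M⁻¹ s⁻¹)
    reagent + catalyst intermediate A → catalyst intermediate B (k = 0.110 M⁻¹ s⁻¹)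

Set the clock against this flask: after 3.00 h it allows 93.3% of the reagent where the flask holds 64.7%, and at 30.0 h, inside the clock's 44.9 h, reagent, the limiting reagent, is down to 0.948% with 57% of the substrate left. At 10.8 h the path through catalyst intermediate A uses reagent just 1.6 times as fast as self-condensation, and at 30.0 h more reagent sits in self-condensation product than in released group, 0.946 M against 0.738 M.

The numbers in the tables were generated by integration on assumed constants; noise was put on by code.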